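## The problem

Compound 24 is a 5,7-dihydroxy-6,8-diprenylflavone whose ring B is tied back to C3 by a methylene (C9) and an oxygen-bearing methine (C10), so that C2, C3, C9, C10, the ether oxygen, C2' and C1' form a seven-membered oxepine (ring D) fused to the chromone (ring C) and to ring B. Flavone numbering is used for rings A, B and C throughout. The single stereocentre, C10 (R), carries the 2-hydroxypropan-2-yl group and is remote from every other functional element: nothing in the skeleton can induce it and it can steer nothing else, so it has to enter enantiopure and be kept away from ionising or enolising events at its own carbon. Ring A is hexasubstituted, and its two prenyl groups sit next to phenolic oxygens: protic acid closes such pairs to chromans, and halonium or oxidising reagents attack the alkenes, so ring C has to reach the flavone oxidation level without an oxidation step and the final unmasking must be mild. The tertiary alcohol is a second group that dislikes strong acid. What opens the structure is the position of C4: the carbonyl lies between C4a, a fully substituted carbon of ring A, and C3, which is also a member of ring D, so C4 can be delivered as carbon monoxide between an aryl halide and the enolate of a ring D ketone. Two symmetry features make this clean: ring A with three like oxygen substituents is symmetric about the C4a–C7 axis, and the ring D ketone has only one enolisable carbon.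

## Retrosynthesis

**O1–C2 and the protecting groups.** Target 24 is traced to the open 1,3-diketone 22 (through its desilylated form 23), in which ring A carries three MOM ethers, the 4'-oxygen a triisopropylsilyl group, and C3 the aroyl group. A chalcone-type precursor would need an oxidant after the prenyl groups are present; this cut needs only loss of water. Because ring A of 22 is symmetric, either ortho oxygen closes ring C to the same chromone. The forward step asks for fluoride and then acid mild enough to spare the prenyl groups and the tertiary alcohol.

**C4a–C4 and C4–C3 together.** Diketone 22 is cut on both sides of C4 into aryl iodide 9, carbon monoxide 21 and benzoxepinone 20. Cutting only C4–C3 would need a 2,6-dioxygenated, 3,5-dialkylated benzoyl electrophile with a badly shielded carbonyl. Cutting only C4a–C4 would need a β-keto acid derivative of ring D as acylating agent. With CO in between, the hindered partner is only an aryl iodide. Rings B and D and the stereocentre arrive finished in 20, the whole of ring A in 9, and the two halves are of similar size. The forward reaction must make CO insertion faster than direct α-arylation and give C- rather than O-acylation.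

**Ring A iodide.** Iodide 9 is taken back through 7 and 5 to the tris-MOM ether 2 of phloroglucinol 1, removing the C–I bond and then the two prenyl C–C bonds (prenyl bromide 3). Each bond is formed at a ring position flanked by two MOM ethers, the best case for directed ortho-metalation. Direct C-prenylation of 1 gives mixtures of O-, mono-, poly- and gem-alkylated products, and electrophilic iodination would attack the prenyl alkenes. The forward steps ask for ring lithiation in preference to deprotonation of the prenyl CH2 groups.

**Aryl–carbonyl bond of ring D.** Ketone 20 is opened at the bond between the ring B carbon and the ketone carbon to give the aryl bromide N-methoxy-N-methylamide 18 (Parham cyclisation). Friedel–Crafts closure of the corresponding acid would have the right regiochemistry, but its strong acid is incompatible with the tertiary alcohol. Closure at the C10–O bond with the ketone present invites cyclopropane formation by the enolate. Amide 18 is acyclic and comes from lactone 17 by aminolysis. Lactone 17 comes from diester 15 by double methyl addition to the methyl ester and lactonisation onto the tert-butyl ester, which keeps the two carboxyl groups of the glutarate distinct.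

**C10–O bond and the stereocentre.** Diester 15 is cut at the aryl ether bond into phenol 14 and the (S)-hydroxy diester 12, joined by Mitsunobu inversion. An α-hydroxy ester is the best substrate for this reaction, whereas the same bond next to the finished tertiary carbinol would be neopentyl-like and prone to epoxide formation. Hydroxy diester 12 comes from L-glutamic acid 5-tert-butyl ester 10 via hydroxy acid 11 (diazotisation with retention, then methylation). Phenol 14 comes from 4-bromoresorcinol 13 by silylation of the less hindered hydroxyl. The forward steps ask for clean inversion and for site-selective silylation.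

## Roads not taken

**Alternative 1: ring A last, by benzannulation on a pyranone.** The cut removes C5–C6, C7–C8 and C4a–C5. In the forward sense, diazo ketone A2, attached to a γ-pyranone that already carries rings B and D, is photolysed to a prenyl(pyranonyl)ketene. This adds the prenyl siloxyalkyne A3 in a [2+2] sense and, after four-electron ring opening and six-electron ring closure, gives the tetracyclic flavone A1 with a free 5-hydroxyl and a silylated 7-oxygen.
- Merits: every ring A substituent is placed by the mechanism, no symmetric intermediate is needed, and the two ring A oxygens emerge differentiated.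
- Weak points: the γ-pyranone chromophore is itself photolabile. The carbene and ketene intermediates have two prenyl alkenes within reach for cyclopropanation or intramolecular [2+2] addition. A2 requires the complete B/C/D tricycle plus a diazo transfer next to a prenyl group, so the most valuable material enters the least predictable step after a long linear sequence.
- Comparison: in regiochemical certainty it equals the chosen plan and would be better for an unsymmetrical ring A. Here both ring A phenols end up free, so the differentiation buys nothing, and the chosen plan offers a convergent union of two independently made halves in step 12.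

**Alternative 2: ring D closed at C9–C10 by auxiliary-controlled glycolate alkylation.** The cut is C9–C10. The sodium enolate of the aryloxyacetyl oxazolidinone in the 3-(bromomethyl)flavone A5 displaces bromide, closing ring D and setting C10 to give A4.
- Merits: the flavone is built by classical chemistry, the stereocentre is made late together with the ring, and the auxiliary is cheap.
- Weak points: the facial control of such imide enolates is established for free electrophiles. Here the electrophile is tethered through the C2–C1' axis and must react through a seven-membered cyclic transition state, so the sense and level of induction cannot be predicted. The 3-halomethylchromone is also open to attack at C2. After closure the imide must be turned into the dimethyl carbinol with methyl organometallics in the presence of the chromone carbonyl, adding two or three steps on the complete skeleton.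
- Comparison: it is better in needing no carbon monoxide and no anionic seven-membered ketone closure. The chosen plan offers instead a stereocentre taken from glutamic acid with no selectivity question, and a carbinol made before any chromone exists.

**Alternative 3: C2=C3 formed inside the oxepine by intramolecular aldol condensation.** The cut is the C2–C3 bond. Keto aldehyde A7 (ring A aryl ketone, chain through C9 and C10, ring B aldehyde) condenses to the cyclic 2'-hydroxychalcone A6, closing ring D; ring C would then be closed oxidatively.
- Merits: C10 can come from the same Mitsunobu chemistry, no palladium or gas is needed, and ring D and the C2–C3 bond form in one base-mediated step.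
- Weak points: A6 is one oxidation level below a flavone. The reagents that convert 2'-hydroxychalcones into flavones (iodine in DMSO, DDQ, selenium dioxide) are the ones that cyclise or oxidise ortho-prenyl phenols. The aldol must also close a seven-membered ring from the enolate of a doubly ortho-substituted aryl ketone, and A7 still requires the hindered ring A ketone to be made.
- Comparison: it is equal in how C10 is made and simpler in equipment. The chosen plan reaches the diketone, which is already at the flavone oxidation level, so nothing oxidising touches the prenyl groups.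

Key step: step 12

Remark: the tertiary hydroxyl is carried unprotected from step 10 onwards, as its lithium alkoxide in step 11 and as the free, hindered alcohol in step 12.

## Route

Step 1
Reactants: 1 phloroglucinol (benzene-1,3,5-triol)
Product: 2 1,3,5-tris(methoxymethoxy)benzene
Conditions: MOMCl, i-Pr2NEt, DMF, 0 °C → rt
Reagents that add atoms: chloromethyl methyl ether, COCCl
Why: O-alkylation of all three phenols (MOM protection); the acetals protect the phenols and serve as ortho-directing groups for the three lithiations that follow.

Step 2
Reactants: 2 1,3,5-tris(methoxymethoxy)benzene; 3 prenyl bromide (1-bromo-3-methylbut-2-ene)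
Product: 5 1,3,5-tris(methoxymethoxy)-2-(3-methylbut-2-enyl)benzene, via 2,4,6-tris(methoxymethoxy)phenyllithium 4 (not isolated)
Conditions: n-BuLi, TMEDA, THF, 0 °C; then 3, −78 °C → rt
Reagents that add atoms: none
Why: Directed ortho-metalation at a position flanked by two MOM ethers, then SN2 allylation of the aryllithium at the primary carbon of the allylic bromide; all three ring positions are equivalent, so only one product can form.

Step 3
Reactants: 5 1,3,5-tris(methoxymethoxy)-2-(3-methylbut-2-enyl)benzene; 3 prenyl bromide
Product: 7 1,3,5-tris(methoxymethoxy)-2,4-bis(3-methylbut-2-enyl)benzene, via 2,4,6-tris(methoxymethoxy)-3-(3-methylbut-2-enyl)phenyllithium 6 (not isolated)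
Conditions: n-BuLi, TMEDA, THF, 0 °C; then 3, −78 °C → rt
Reagents that add atoms: none
Why: Second directed ortho-metalation and allylation; the two remaining ring hydrogens are equivalent and each lies between two MOM ethers, which should favour ring lithiation over deprotonation of the prenyl CH2.

Step 4
Reactants: 7 1,3,5-tris(methoxymethoxy)-2,4-bis(3-methylbut-2-enyl)benzene
Product: 9 1-iodo-2,4,6-tris(methoxymethoxy)-3,5-bis(3-methylbut-2-enyl)benzene, via 2,4,6-tris(methoxymethoxy)-3,5-bis(3-methylbut-2-enyl)phenyllithium 8 (not isolated)
Conditions: n-BuLi, TMEDA, THF, 0 °C; then I2 (1.05 equiv), −78 °C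
Reagents that add atoms: iodine, II
Why: Third directed ortho-metalation at the last ring hydrogen and iodine quench of the aryllithium; this places iodine without exposing the prenyl alkenes to an electrophilic iodinating agent.

Step 5
Reactants: 10 L-glutamic acid 5-tert-butyl ester
Product: 11 (2S)-5-tert-butoxy-2-hydroxy-5-oxopentanoic acid
Conditions: NaNO2, AcOH, H2O, 0 °C → rt
Reagents that add atoms: water, O
Why: Diazotisation of an α-amino acid; the neighbouring carboxylate displaces nitrogen to an α-lactone that water opens, two inversions giving net retention, so the (S) configuration of 10 is kept; the tert-butyl ester should tolerate cold dilute acetic acid.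

Step 6
Reactants: 11 (2S)-5-tert-butoxy-2-hydroxy-5-oxopentanoic acid
Product: 12 5-tert-butyl 1-methyl (2S)-2-hydroxypentanedioate
Conditions: MeI, KHCO3, DMF, rt
Reagents that add atoms: iodomethane, CI
Why: SN2 alkylation of the carboxylate under bicarbonate, too weak a base to touch the alcohol, the stereocentre or the tert-butyl ester; the two carboxyl groups are now distinguishable.

Step 7
Reactants: 13 4-bromoresorcinol (4-bromobenzene-1,3-diol)
Product: 14 2-bromo-5-(triisopropylsilyloxy)phenol
Conditions: TIPSCl (1.0 equiv), imidazole, CH2Cl2, 0 °C
Reagents that add atoms: chlorotri(propan-2-yl)silane, CC(C)[Si](Cl)(C(C)C)C(C)C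
Why: Sterically controlled monosilylation; the hydroxyl next to bromine is shielded and hydrogen-bonded to the halogen, so the bulky silyl chloride should go to the remote hydroxyl, leaving the ortho-bromo phenol free for etherification.

Step 8
Reactants: 12 5-tert-butyl 1-methyl (2S)-2-hydroxypentanedioate; 14 2-bromo-5-(triisopropylsilyloxy)phenol
Product: 15 5-tert-butyl 1-methyl (2R)-2-[2-bromo-5-(triisopropylsilyloxy)phenoxy]pentanedioate
Conditions: PPh3, DIAD, THF, 0 °C → rt
Reagents that add atoms: none
Why: Mitsunobu etherification; the acidic ortho-bromo phenol displaces the activated oxygen at the α-carbon of the hydroxy ester by SN2 with inversion, converting (S) into the (R) centre that becomes C10 of the target.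

Step 9
Reactants: 15 5-tert-butyl 1-methyl (2R)-2-[2-bromo-5-(triisopropylsilyloxy)phenoxy]pentanedioate
Product: 17 (5R)-5-[2-bromo-5-(triisopropylsilyloxy)phenoxy]-6,6-dimethyloxan-2-one, via hydroxy tert-butyl ester 16 (not isolated)
Conditions: MeMgBr (2.2 equiv), THF, −40 → 0 °C; aq. NH4Cl; then p-TsOH·H2O (cat.), toluene, 60 °C
Reagents that add atoms: methylmagnesium bromide, C[Mg]Br
Why: Grignard double addition to the unhindered, inductively activated α-aryloxy methyl ester while the tert-butyl ester is spared, then acid-catalysed lactonisation of the tertiary alcohol onto the tert-butyl ester with loss of isobutene; the stereocentre is not α to any carbonyl after the first stage and is not involved in the second.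

Step 10
Reactants: 17 (5R)-5-[2-bromo-5-(triisopropylsilyloxy)phenoxy]-6,6-dimethyloxan-2-one
Product: 18 (4R)-4-[2-bromo-5-(triisopropylsilyloxy)phenoxy]-5-hydroxy-N-methoxy-N,5-dimethylhexanamide
Conditions: MeNH(OMe)·HCl, i-PrMgCl, THF, −20 → 0 °C
Reagents that add atoms: N,O-dimethylhydroxylamine hydrochloride, CNOC.Cl
Why: Aminolysis of a lactone by the preformed magnesium amide of N,O-dimethylhydroxylamine; it frees the tertiary alcohol and turns the carboxyl carbon into an acylating group that stops at the ketone stage, and the preformed amide should leave the aryl bromide untouched at this temperature.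

Step 11
Reactants: 18 (4R)-4-[2-bromo-5-(triisopropylsilyloxy)phenoxy]-5-hydroxy-N-methoxy-N,5-dimethylhexanamide
Product: 20 (2R)-2-(2-hydroxypropan-2-yl)-8-(triisopropylsilyloxy)-3,4-dihydro-1-benzoxepin-5(2H)-one, via O,C-dilithio derivative 19 (not isolated)
Conditions: t-BuLi (3.2 equiv), THF, −78 → −20 °C; aq. NH4Cl
Reagents that add atoms: none
Why: Parham cyclisation; the first equivalent of t-BuLi forms the lithium alkoxide, bromine–lithium exchange then gives the aryllithium, which attacks the N-methoxy-N-methylamide in a 7-exo-trig sense, and the chelated tetrahedral intermediate releases the ketone only on work-up, so over-addition is excluded and the C2 stereocentre is untouched.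

Step 12
Reactants: 9 1-iodo-2,4,6-tris(methoxymethoxy)-3,5-bis(3-methylbut-2-enyl)benzene; 20 (2R)-2-(2-hydroxypropan-2-yl)-8-(triisopropylsilyloxy)-3,4-dihydro-1-benzoxepin-5(2H)-one; 21 carbon monoxide
Product: 22 (2R)-2-(2-hydroxypropan-2-yl)-4-[2,4,6-tris(methoxymethoxy)-3,5-bis(3-methylbut-2-enyl)benzoyl]-8-(triisopropylsilyloxy)-3,4-dihydro-1-benzoxepin-5(2H)-one (C4 epimers and enol forms)
Conditions: Pd(dba)2 (5 mol %), Xantphos (6 mol %), MgCl2 (2 equiv), Et3N (4 equiv), 21 (1 atm), 1,4-dioxane, 80 °C
Reagents that add atoms: none
Why: Zerovalent palladium carrying the wide-bite-angle bisphosphine inserts into the C–I bond of 9, and the aryl group, pushed out of plane by its two ortho MOM ethers, should take up CO quickly to give the aroylpalladium iodide (divalent palladium). MgCl2 and Et3N enolise 20 at C4, its only enolisable carbon, helped by chelation of magnesium between the ketone oxygen and the ring ether oxygen; the enolate replaces iodide on palladium and reductive elimination forms the second C–C bond, so C4a–C4 and C4–C3 of the flavone are made in one operation. The closest known reaction type is the palladium-catalysed carbonylative α-arylation of aryl alkyl ketones with aryl iodides to give 1,3-diketones. No ring is closed: rings B and D arrive intact in 20 and ring A in 9. The new stereocentre at the diketone carbon is not controlled and need not be, since 22 is held as its magnesium chelate under the conditions, which drives the reaction, and the carbon becomes sp2 in step 13. The existing stereocentre lies two carbons from the enolate carbon and bears no acidic hydrogen, so it can neither epimerise nor be lost by elimination. The selectivity needed is carbonylation ahead of direct α-arylation and C- ahead of O-acylation; the two ortho substituents (slow transmetalation at arylpalladium, fast CO insertion), the CO atmosphere and the soft magnesium enolate should secure it, and the tertiary alcohol is too hindered to intercept the aroylpalladium. Neither partner has a regiochemical choice, because 9 is symmetric and 20 has one α-carbon.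

Step 13
Reactants: 22 (2R)-2-(2-hydroxypropan-2-yl)-4-[2,4,6-tris(methoxymethoxy)-3,5-bis(3-methylbut-2-enyl)benzoyl]-8-(triisopropylsilyloxy)-3,4-dihydro-1-benzoxepin-5(2H)-one
Product: 24 CNP0328977.2 (target oxepinoflavone), via 4'-hydroxy diketone 23 (not isolated)
Conditions: TBAF, THF, 0 °C; then 3 M HCl (aq.), MeOH, 40 °C
Reagents that add atoms: none
Why: Fluoride cleaves the aryl silyl ether; acid methanolysis then removes the three MOM acetals, and a freed ortho phenol adds to the ring D ketone and water is lost (cyclodehydration of an o-hydroxyaryl 1,3-diketone to a chromone), forming O1–C2; ring A is symmetric, so either ortho hydroxyl gives the same 5,7-dihydroxy-6,8-diprenyl pattern, and C10 is not touched.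

## Compound list

1 | phloroglucinol (benzene-1,3,5-triol) | Oc1cc(O)cc(O)c1 | starting material
2 | 1,3,5-tris(methoxymethoxy)benzene | COCOc1cc(OCOC)cc(OCOC)c1 | intermediate
3 | prenyl bromide (1-bromo-3-methylbut-2-ene) | CC(C)=CCBr | starting material
4 | 2,4,6-tris(methoxymethoxy)phenyllithium | [Li]c1c(OCOC)cc(OCOC)cc1OCOC | intermediate
5 | 1,3,5-tris(methoxymethoxy)-2-(3-methylbut-2-enyl)benzene | COCOc1cc(OCOC)c(CC=C(C)C)c(OCOC)c1 | intermediate
6 | 2,4,6-tris(methoxymethoxy)-3-(3-methylbut-2-enyl)phenyllithium | COCOc1cc(OCOC)c(CC=C(C)C)c(OCOC)c1[Li] | intermediate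
7 | 1,3,5-tris(methoxymethoxy)-2,4-bis(3-methylbut-2-enyl)benzene | COCOc1cc(OCOC)c(CC=C(C)C)c(OCOC)c1CC=C(C)C | intermediate
8 | 2,4,6-tris(methoxymethoxy)-3,5-bis(3-methylbut-2-enyl)phenyllithium | [Li]c1c(OCOC)c(CC=C(C)C)c(OCOC)c(CC=C(C)C)c1OCOC | intermediate
9 | 1-iodo-2,4,6-tris(methoxymethoxy)-3,5-bis(3-methylbut-2-enyl)benzene | CC(C)=CCc1c(OCOC)c(CC=C(C)C)c(OCOC)c(I)c1OCOC | intermediate
10 | L-glutamic acid 5-tert-butyl ester | N[C@@H](CCC(=O)OC(C)(C)C)C(=O)O | starting material
11 | (2S)-5-tert-butoxy-2-hydroxy-5-oxopentanoic acid | O[C@@H](CCC(=O)OC(C)(C)C)C(=O)O | intermediate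
12 | 5-tert-butyl 1-methyl (2S)-2-hydroxypentanedioate | COC(=O)[C@@H](O)CCC(=O)OC(C)(C)C | intermediate
13 | 4-bromoresorcinol (4-bromobenzene-1,3-diol) | Oc1ccc(Br)c(O)c1 | starting material
14 | 2-bromo-5-(triisopropylsilyloxy)phenol | Oc1cc(O[Si](C(C)C)(C(C)C)C(C)C)ccc1Br | intermediate
15 | 5-tert-butyl 1-methyl (2R)-2-[2-bromo-5-(triisopropylsilyloxy)phenoxy]pentanedioate | COC(=O)[C@@H](CCC(=O)OC(C)(C)C)Oc1cc(O[Si](C(C)C)(C(C)C)C(C)C)ccc1Br | intermediate
16 | tert-butyl (4R)-4-[2-bromo-5-(triisopropylsilyloxy)phenoxy]-5-hydroxy-5-methylhexanoate | CC(C)(O)[C@@H](CCC(=O)OC(C)(C)C)Oc1cc(O[Si](C(C)C)(C(C)C)C(C)C)ccc1Br | intermediate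
17 | (5R)-5-[2-bromo-5-(triisopropylsilyloxy)phenoxy]-6,6-dimethyloxan-2-one | CC1(C)OC(=O)CC[C@H]1Oc1cc(O[Si](C(C)C)(C(C)C)C(C)C)ccc1Br | intermediate
18 | (4R)-4-[2-bromo-5-(triisopropylsilyloxy)phenoxy]-5-hydroxy-N-methoxy-N,5-dimethylhexanamide | CON(C)C(=O)CC[C@H](C(C)(C)O)Oc1cc(O[Si](C(C)C)(C(C)C)C(C)C)ccc1Br | intermediate
19 | O,C-dilithio derivative of 18 (lithium alkoxide; aryllithium in place of the bromide) | CON(C)C(=O)CC[C@H](C(C)(C)O[Li])Oc1cc(O[Si](C(C)C)(C(C)C)C(C)C)ccc1[Li] | intermediate
20 | (2R)-2-(2-hydroxypropan-2-yl)-8-(triisopropylsilyloxy)-3,4-dihydro-1-benzoxepin-5(2H)-one | O=C1CC[C@H](C(C)(C)O)Oc2cc(O[Si](C(C)C)(C(C)C)C(C)C)ccc21 | intermediate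
21 | carbon monoxide | [C-]#[O+] | starting material
22 | (2R)-2-(2-hydroxypropan-2-yl)-4-[2,4,6-tris(methoxymethoxy)-3,5-bis(3-methylbut-2-enyl)benzoyl]-8-(triisopropylsilyloxy)-3,4-dihydro-1-benzoxepin-5(2H)-one, C4 unspecified | CC(C)=CCc1c(OCOC)c(CC=C(C)C)c(OCOC)c(C(=O)C2C[C@H](C(C)(C)O)Oc3cc(O[Si](C(C)C)(C(C)C)C(C)C)ccc3C2=O)c1OCOC | intermediate
23 | (2R)-8-hydroxy-2-(2-hydroxypropan-2-yl)-4-[2,4,6-tris(methoxymethoxy)-3,5-bis(3-methylbut-2-enyl)benzoyl]-3,4-dihydro-1-benzoxepin-5(2H)-one, C4 unspecified | CC(C)=CCc1c(OCOC)c(CC=C(C)C)c(OCOC)c(C(=O)C2C[C@H](C(C)(C)O)Oc3cc(O)ccc3C2=O)c1OCOC | intermediate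
24 | CNP0328977.2: 5,7,4'-trihydroxy-6,8-bis(3-methylbut-2-enyl)flavone with C3 joined through C9H2 and (10R)-C10H[C(CH3)2OH] to the 2'-oxygen (oxepine ring D) | CC(C)=CCc1c(O)c(CC=C(C)C)c2oc3c(c(=O)c2c1O)C[C@H](C(C)(C)O)Oc1cc(O)ccc1-3 | target

## Step count and least certain steps

Total step count: 13. Longest linear sequence: 8 steps (steps 5, 6, 8, 9, 10, 11, 12, 13, from 10).

**Step 12 (key step).** Turnover may stall because both oxidative addition and the final C–C bond formation are slowed by the two ortho MOM ethers on an electron-rich ring. The aroylpalladium intermediate may then be diverted by reduction, or soft enolisation of the electron-rich ketone may be too slow to capture it. MgCl2 at 80 °C may also begin to strip a chelated MOM group. The fallback makes the same C4–C3 bond by acyl transfer without CO; it sets out from 7 (and uses 20) and returns at 22. Lithiation of 7 as in step 4 and quenching of 8 with CO2 should give 2,4,6-tris(methoxymethoxy)-3,5-bis(3-methylbut-2-enyl)benzoic acid F1. 1-(Methylsulfonyl)benzotriazole and Et3N convert it into 1H-benzotriazol-1-yl [2,4,6-tris(methoxymethoxy)-3,5-bis(3-methylbut-2-enyl)phenyl]methanone F2. The lithium enolate of 20 (LiN(SiMe3)2, 3 equiv, THF, −78 °C) is then C-acylated by F2 to give 22.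

**Step 11.** The aryllithium may be lost before the slower seven-membered ring closure, by proton transfer from the CH2 next to the amide or by re-lactonisation through the lithium alkoxide; t-BuLi may also attack the amide directly. The fallback closes the ring by a Heck reaction and reveals the ketone afterwards; it sets out from 17 and returns at 20. Reduction of 17 with i-Bu2AlH at −78 °C gives (5R)-5-[2-bromo-5-(triisopropylsilyloxy)phenoxy]-6,6-dimethyloxan-2-ol F3. Methylenation with Ph3P=CH2 opens the lactol to (3R)-3-[2-bromo-5-(triisopropylsilyloxy)phenoxy]-2-methylhept-6-en-2-ol F4. A 7-exo Heck cyclisation (Pd(OAc)2, P(o-tol)3, Et3N, MeCN, 80 °C) gives 2-[(2R)-5-methylidene-8-(triisopropylsilyloxy)-2,3,4,5-tetrahydro-1-benzoxepin-2-yl]propan-2-ol F5. Lemieux–Johnson cleavage of the exocyclic alkene (OsO4 cat., NaIO4, 2,6-lutidine, dioxane/water) gives 20.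

**Step 7.** Site selectivity of the silylation may be poor, giving the other monosilyl ether and the bis-silyl ether. The fallback fixes the regiochemistry with an ester that is already in place; it sets out from commercial 3-hydroxyphenyl benzoate F6 instead of 13 (no route compound precedes it) and returns at 14. Bromination with NBS in MeCN para to the free hydroxyl gives 2-bromo-5-hydroxyphenyl benzoate F7. Silylation (TIPSCl, imidazole) gives 2-bromo-5-(triisopropylsilyloxy)phenyl benzoate F8. Aminolysis of the benzoate with n-butylamine in THF gives 14.

**Step 13.** During acid cleavage of the MOM ethers, a freed phenol may add across the neighbouring prenyl double bond (chroman formation) or the tertiary alcohol may lose water before cyclodehydration is complete. The fallback separates deprotection from ring closure and replaces the proton acid in the deprotection; it sets out from 22 and returns at 24. TBAF gives 23, which is isolated. ZnBr2 and propane-1-thiol in CH2Cl2 at 0 °C transfer the three methoxymethyl groups to sulfur, giving (2R)-8-hydroxy-2-(2-hydroxypropan-2-yl)-4-[2,4,6-trihydroxy-3,5-bis(3-methylbut-2-enyl)benzoyl]-3,4-dihydro-1-benzoxepin-5(2H)-one F9. Catalytic pyridinium p-toluenesulfonate in toluene at 50 °C then dehydrates its hemiketal to 24.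

## Further compounds

F1 | step 12 | 2,4,6-tris(methoxymethoxy)-3,5-bis(3-methylbut-2-enyl)benzoic acid | CC(C)=CCc1c(OCOC)c(CC=C(C)C)c(OCOC)c(C(=O)O)c1OCOC
F2 | step 12 | 1H-benzotriazol-1-yl [2,4,6-tris(methoxymethoxy)-3,5-bis(3-methylbut-2-enyl)phenyl]methanone | CC(C)=CCc1c(OCOC)c(CC=C(C)C)c(OCOC)c(C(=O)n2nnc3ccccc32)c1OCOC
F3 | step 11 | (5R)-5-[2-bromo-5-(triisopropylsilyloxy)phenoxy]-6,6-dimethyloxan-2-ol | CC1(C)OC(O)CC[C@H]1Oc1cc(O[Si](C(C)C)(C(C)C)C(C)C)ccc1Br
F4 | step 11 | (3R)-3-[2-bromo-5-(triisopropylsilyloxy)phenoxy]-2-methylhept-6-en-2-ol | C=CCC[C@H](C(C)(C)O)Oc1cc(O[Si](C(C)C)(C(C)C)C(C)C)ccc1Br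
F5 | step 11 | 2-[(2R)-5-methylidene-8-(triisopropylsilyloxy)-2,3,4,5-tetrahydro-1-benzoxepin-2-yl]propan-2-ol | C=C1CC[C@H](C(C)(C)O)Oc2cc(O[Si](C(C)C)(C(C)C)C(C)C)ccc21
F6 | step 7 | 3-hydroxyphenyl benzoate | Oc1cccc(OC(=O)c2ccccc2)c1
F7 | step 7 | 2-bromo-5-hydroxyphenyl benzoate | Oc1ccc(Br)c(OC(=O)c2ccccc2)c1
F8 | step 7 | 2-bromo-5-(triisopropylsilyloxy)phenyl benzoate | CC(C)[Si](Oc1ccc(Br)c(OC(=O)c2ccccc2)c1)(C(C)C)C(C)C
F9 | step 13 | (2R)-8-hydroxy-2-(2-hydroxypropan-2-yl)-4-[2,4,6-trihydroxy-3,5-bis(3-methylbut-2-enyl)benzoyl]-3,4-dihydro-1-benzoxepin-5(2H)-one | CC(C)=CCc1c(O)c(CC=C(C)C)c(O)c(C(=O)C2C[C@H](C(C)(C)O)Oc3cc(O)ccc3C2=O)c1O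
A1 | alternative 1 | tetracyclic oxepinoflavone with free 5-hydroxyl, 7-triisopropylsilyloxy, 6,8-diprenyl, 4'-methoxymethoxy and the (10R) carbinol as its triethylsilyl ether | CC(C)=CCc1c(O[Si](C(C)C)(C(C)C)C(C)C)c(CC=C(C)C)c2oc3c(c(=O)c2c1O)C[C@H](C(C)(C)O[Si](CC)(CC)CC)Oc1cc(OCOC)ccc1-3
A2 | alternative 1 | diazo ketone: 2-diazo-5-methylhex-4-enoyl group on the free α-position of the γ-pyranone fused to rings D and B (4'-methoxymethoxy, triethylsilyl carbinol ether, R) | CC(C)=CCC(=[N+]=[N-])C(=O)c1cc(=O)c2c(o1)-c1ccc(OCOC)cc1O[C@@H](C(C)(C)O[Si](CC)(CC)CC)C2
A3 | alternative 1 | 5-methyl-1-(triisopropylsilyloxy)hex-4-en-1-yne | CC(C)=CCC#CO[Si](C(C)C)(C(C)C)C(C)C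
A4 | alternative 2 | tris-MOM oxepinoflavone with C10 carrying the (4S)-4-benzyl-2-oxazolidinone imide in place of the carbinol | CC(C)=CCc1c(OCOC)c(CC=C(C)C)c2oc3c(c(=O)c2c1OCOC)C[C@H](C(=O)N2C(=O)OC[C@@H]2Cc2ccccc2)Oc1cc(OCOC)ccc1-3
A5 | alternative 2 | 3-(bromomethyl)-5,7,4'-tris(methoxymethoxy)-6,8-diprenylflavone whose 2'-oxygen carries the acetyl (4S)-4-benzyl-2-oxazolidinone imide | CC(C)=CCc1c(OCOC)c(CC=C(C)C)c2oc(-c3ccc(OCOC)cc3OCC(=O)N3C(=O)OC[C@@H]3Cc3ccccc3)c(CBr)c(=O)c2c1OCOC
A6 | alternative 3 | 4-aroyl-2,3-dihydro-1-benzoxepine (cyclic 2'-hydroxychalcone, ring C open, R) | CC(C)=CCc1c(OCOC)c(CC=C(C)C)c(O)c(C(=O)C2=Cc3ccc(OCOC)cc3O[C@@H](C(C)(C)O)C2)c1OCOC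
A7 | alternative 3 | keto aldehyde: ring A aryl ketone joined through CH2CH2 and the (R) aryloxy methine carrying the carbinol to the 2-formyl-5-(methoxymethoxy)phenyl ether | CC(C)=CCc1c(OCOC)c(CC=C(C)C)c(O)c(C(=O)CC[C@H](C(C)(C)O)Oc2cc(OCOC)ccc2C=O)c1OCOC
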